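The decalin is cut across ring A. A thermal intramolecular Diels–Alder reaction of an open-chain 1,3,9-decatriene forms C1–C2 and C5–C10 in one operation, closing rings A and B and setting C1, C5 and C10. It exploits the six-membered ring A (C1, C2, C3, C4, C5, C10) with its 1,4-related carbinols: the cycloadduct's C3=C4 alkene is hydrated to the C4 tertiary alcohol, and a C1–B bond from an (E)-alkenylboronate dienophile (C10=C1) becomes C1–OH. The precursor is a chain carrying the C6/C7/C8 triad (silyl ether, ethynyl, PMB ether), the 2-methyl diene C2=C3–C4=C5 and the boronate; the ethynyl group later becomes the acrylate.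

Key step: step 12

Remark: eudesmane numbering is used for every compound (C1–C10 decalin carbons, C11–C13 acrylate, C14 on C10, C15 on C4); β is the face of the C10 methyl group; the target is methyl 8α-acetoxy-1β,4α,6α-trihydroxyeudesm-11(13)-en-12-oate, (1R,4R,5S,6S,7S,8S,10R). Bpin = 4,4,5,5-tetramethyl-1,3,2-dioxaborolan-2-yl, PMB = 4-methoxybenzyl, TBS = tert-butyldimethylsilyl.

Step 1
Reactants: 1 (S)-glycidyl trityl ether
Product: 2 (2S)-1-(trityloxy)pent-4-yn-2-ol
Conditions: LiC≡CH·H2NCH2CH2NH2, DMSO, 0 °C to rt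
Reagents that add atoms: lithium acetylide ethylenediamine complex, [Li+].[C-]#C.NCCN
Why: Epoxide ring opening (SN2) by the acetylide at the unsubstituted epoxide carbon (C9) leaves the C8 stereocentre of the chiral-pool epoxide untouched.

Step 2
Reactants: 2 (2S)-1-(trityloxy)pent-4-yn-2-ol
Product: 3 PMB ether of 2
Conditions: NaH, 4-methoxybenzyl chloride, Bu4NI (cat.), DMF, 0 °C to rt
Reagents that add atoms: 4-methoxybenzyl chloride, COc1ccc(CCl)cc1
Why: Williamson ether synthesis at the C8 alkoxide installs the ether that later serves as chelating group, with no stereocentre touched.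

Step 3
Reactants: 3 PMB ether
Product: 4 (E)-alkenyl pinacol boronate (C10 methyl, C1 boron)
Conditions: CuCl (cat.), Xantphos (cat.), NaOtBu, B2pin2, MeI, THF, rt
Reagents that add atoms: bis(pinacolato)diboron, CC1(C)OB(OC1(C)C)B1OC(C)(C)C(C)(C)O1; iodomethane, CI
Why: Copper-catalysed carboboration (methylboration) of the terminal alkyne: syn addition of the boryl–copper species puts boron on the terminal carbon C1, and methylation of the alkenyl–copper bond with retention gives the (E)-alkene with CH3 and boron cis.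

Step 4
Reactants: 4 trityl ether
Product: 5 primary alcohol (C7–OH)
Conditions: TsOH·H2O (cat.), MeOH/CH2Cl2, rt
Reagents that add atoms: none
Why: Acid-catalysed solvolysis of the trityl ether through the trityl cation frees the primary alcohol, while the PMB ether and the pinacol boronate persist.

Step 5
Reactants: 5 primary alcohol
Product: 6 α-(PMB-oxy) aldehyde
Conditions: Dess–Martin periodinane, NaHCO3, CH2Cl2, 0 °C to rt
Reagents that add atoms: none
Why: Dess–Martin oxidation under buffered, non-enolising conditions gives the aldehyde without epimerising the α-alkoxy stereocentre C8.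

Step 6
Reactants: 6 aldehyde
Product: 7 (3S,4S)-propargylic alcohol
Conditions: HC≡CMgBr, MgBr2·OEt2, CH2Cl2, −78 °C
Reagents that add atoms: ethynylmagnesium bromide, C#C[Mg]Br
Why: Chelation-controlled (Cram chelate) Grignard addition: magnesium bridges the aldehyde oxygen and the PMB ether oxygen and the alkynyl group attacks the face opposite the C9 chain, which sets C7 syn to C8.

Step 7
Reactants: 7 propargylic alcohol
Product: 8 (3S,4S)-propargylic mesylate
Conditions: MsCl, Et3N, CH2Cl2, −20 °C
Reagents that add atoms: methanesulfonyl chloride, CS(=O)(=O)Cl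
Why: O-Sulfonylation with retention at C7 provides the leaving group for the SN2′ step.

Step 8
Reactants: 9 (2E)-3-methylpent-2-en-4-yn-1-ol
Product: 10 (2E)-3-methylpenta-2,4-dien-1-ol
Conditions: H2 (1 atm), Pd/CaCO3 poisoned with Pb(OAc)2, quinoline, EtOAc, rt
Reagents that add atoms: none
Why: Semi-hydrogenation (Lindlar reduction) of the terminal alkyne stops at the vinyl group and leaves the (E)-trisubstituted alkene as it is.

Step 9
Reactants: 10 dienol
Product: 11 (2E)-3-methylpenta-2,4-dienal
Conditions: MnO2, CH2Cl2, rt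
Reagents that add atoms: none
Why: MnO2 oxidation of the allylic alcohol gives the conjugated dienal without E/Z isomerisation.

Step 10
Reactants: 8 propargylic mesylate; 11 dienal
Product: 13 anti homopropargylic alcohol (C6–OH, C7 ethynyl, C8–OPMB), via allenylzinc 12 (not isolated)
Conditions: Pd(OAc)2 (cat.), PPh3 (cat.), Et2Zn, THF, −78 to −20 °C
Reagents that add atoms: none
Why: Palladium-catalysed propargylation through an allenylzinc reagent (Marshall–Tamaru propargylation): zerovalent palladium displaces the mesylate anti (SN2′), transmetalation gives the chiral allenylzinc 12, and its cyclic SE2′ addition to the aldehyde sets C7 by chirality transfer (net inversion) and C6 anti to the C8 branch.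

Step 11
Reactants: 13 homopropargylic alcohol
Product: 14 C6 TBS ether (cyclisation precursor)
Conditions: TBSOTf, 2,6-lutidine, CH2Cl2, −78 °C
Reagents that add atoms: tert-butyldimethylsilyl trifluoromethanesulfonate, CC(C)(C)[Si](C)(C)OS(=O)(=O)C(F)(F)F
Why: Silylation of the C6 hydroxyl with the silyl triflate and a hindered base proceeds with retention and, at −78 °C, without ionising the allylic carbinol.

Step 12
Reactants: 14 triene
Product: 15 trans-fused Δ3-octalin (1β-Bpin, 5α-H, 6α-OTBS, 7β-ethynyl, 8α-OPMB, 10β-CH3)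
Conditions: toluene (high dilution), BHT (cat.), 175 °C, sealed tube
Reagents that add atoms: none
Why: Thermal, concerted [4+2] cycloaddition (type 1 intramolecular Diels–Alder reaction) between the C2=C3–C4=C5 diene and the C10=C1 alkenylboronate, the closest known reaction being the Diels–Alder reaction of alkenylboronic esters followed by stereoretentive C–B oxidation. Ring A closes as the new cyclohexene of the cycloaddition and ring B closes at the same time through the four-carbon tether C6–C9 as a fused six-membered ring. C1 follows from suprafacial addition to the (E)-dienophile, which places boron cis to the C10 methyl group (1β). C5 and C10 are set by a chair-like tether in which the C6 silyl ether, the C7 ethynyl group and the C8 PMB ether are all equatorial, giving the trans ring fusion (5α-H, 10β-CH3). The step needs diene π-face selectivity and trans over cis fusion: the C4 methyl group forces the C6–H bond to eclipse the diene (allylic 1,3-strain), which fixes the face on the side of C7, and the three equatorial tether substituents together with the axial preference of CH3 over the boryl-bearing C1 favour the trans-decalin. Both new C–C bonds, the quaternary centre C10 and three stereocentres arise in this single operation.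

Step 13
Reactants: 15 PMB ether
Product: 16 C8 alcohol
Conditions: DDQ, CH2Cl2/pH 7 phosphate buffer, 0 °C
Reagents that add atoms: none
Why: Oxidative cleavage of the PMB ether by DDQ (hydride abstraction, hydrolysis of the hemiacetal) frees only the C8 hydroxyl, with retention.

Step 14
Reactants: 16 C8 alcohol
Product: 17 C8 acetate
Conditions: Ac2O, pyridine, DMAP (cat.), CH2Cl2, rt
Reagents that add atoms: acetic anhydride, CC(=O)OC(C)=O
Why: DMAP-catalysed acylation of the only free hydroxyl group installs the C8 acetate of the target.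

Step 15
Reactants: 17 C1 boronate
Product: 18 1β-alcohol
Conditions: NaBO3·4H2O, THF/H2O, rt
Reagents that add atoms: sodium perborate, [Na+].[Na+].O[B-]1(O)OO[B-](O)(O)OO1
Why: Oxidation of the C–B bond by perborate proceeds by 1,2-migration of C1 from boron to oxygen with retention, giving the 1β-alcohol under conditions mild enough for the acetate.

Step 16
Reactants: 18 Δ3-alkene
Product: 19 4α-tertiary alcohol
Conditions: Co(acac)2 (cat.), PhSiH3, O2 (1 atm), THF, rt
Reagents that add atoms: dioxygen, O=O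
Why: Mukaiyama hydration (hydrogen atom transfer from a cobalt hydride to C3, trapping of the tertiary C4 radical by O2): oxygen should add from the α face, anti to the axial C10 methyl group, to give the equatorial 4α-hydroxyl with Markovnikov regiochemistry, the terminal alkyne being a poor hydrogen-atom acceptor.

Step 17
Reactants: 19 terminal alkyne
Product: 20 methyl acrylate (C6 still silylated)
Conditions: Pd(OAc)2 (cat.), 2-(diphenylphosphino)pyridine, CH3SO3H (cat.), CO (20 bar), MeOH, 50 °C
Reagents that add atoms: carbon monoxide, [C-]#[O+]; methanol, CO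
Why: Palladium-catalysed Markovnikov hydromethoxycarbonylation of the terminal alkyne places CO2CH3 on the internal carbon C11 and creates the C11=C13 methylene, while the silyl ether on O6 prevents capture of the acyl–palladium intermediate as a lactone.

Step 18
Reactants: 20 silyl ether
Product: 21 target, methyl 8α-acetoxy-1β,4α,6α-trihydroxyeudesm-11(13)-en-12-oate
Conditions: HF·pyridine, pyridine, THF, 0 °C to rt
Reagents that add atoms: none
Why: Fluoride-mediated desilylation under buffered conditions frees the C6 hydroxyl without acyl migration or lactonisation.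

Compound list

1 | (S)-2-[(trityloxy)methyl]oxirane ((S)-glycidyl trityl ether) | C(OC(c1ccccc1)(c1ccccc1)c1ccccc1)[C@@H]1CO1 | starting material
2 | (2S)-1-(trityloxy)pent-4-yn-2-ol | C#CC[C@H](O)COC(c1ccccc1)(c1ccccc1)c1ccccc1 | intermediate
3 | 1-methoxy-4-({[(2S)-1-(trityloxy)pent-4-yn-2-yl]oxy}methyl)benzene | C#CC[C@H](OCc1ccc(OC)cc1)COC(c1ccccc1)(c1ccccc1)c1ccccc1 | intermediate
4 | 2-[(1E,4S)-4-[(4-methoxybenzyl)oxy]-2-methyl-5-(trityloxy)pent-1-en-1-yl]-4,4,5,5-tetramethyl-1,3,2-dioxaborolane | C(OC(c1ccccc1)(c1ccccc1)c1ccccc1)[C@@H](OCc1ccc(OC)cc1)C/C(C)=C/B1OC(C)(C)C(C)(C)O1 | intermediate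
5 | (2S,4E)-2-[(4-methoxybenzyl)oxy]-4-methyl-5-(4,4,5,5-tetramethyl-1,3,2-dioxaborolan-2-yl)pent-4-en-1-ol | OC[C@@H](OCc1ccc(OC)cc1)C/C(C)=C/B1OC(C)(C)C(C)(C)O1 | intermediate
6 | (2S,4E)-2-[(4-methoxybenzyl)oxy]-4-methyl-5-(4,4,5,5-tetramethyl-1,3,2-dioxaborolan-2-yl)pent-4-enal | O=C[C@@H](OCc1ccc(OC)cc1)C/C(C)=C/B1OC(C)(C)C(C)(C)O1 | intermediate
7 | (3S,4S,6E)-4-[(4-methoxybenzyl)oxy]-6-methyl-7-(4,4,5,5-tetramethyl-1,3,2-dioxaborolan-2-yl)hept-6-en-1-yn-3-ol | C#C[C@H](O)[C@@H](OCc1ccc(OC)cc1)C/C(C)=C/B1OC(C)(C)C(C)(C)O1 | intermediate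
8 | (3S,4S,6E)-4-[(4-methoxybenzyl)oxy]-6-methyl-7-(4,4,5,5-tetramethyl-1,3,2-dioxaborolan-2-yl)hept-6-en-1-yn-3-yl methanesulfonate | C#C[C@H](OS(C)(=O)=O)[C@@H](OCc1ccc(OC)cc1)C/C(C)=C/B1OC(C)(C)C(C)(C)O1 | intermediate
9 | (2E)-3-methylpent-2-en-4-yn-1-ol | C#C/C(C)=C/CO | starting material
10 | (2E)-3-methylpenta-2,4-dien-1-ol | C=C/C(C)=C/CO | intermediate
11 | (2E)-3-methylpenta-2,4-dienal | C=C/C(C)=C/C=O | intermediate
12 | ethyl[(aS,4S,6E)-4-[(4-methoxybenzyl)oxy]-6-methyl-7-(4,4,5,5-tetramethyl-1,3,2-dioxaborolan-2-yl)hepta-1,2,6-trien-1-yl]zinc (allenylzinc from anti SN2′ displacement) | CC[Zn]C([H])=[C@@]=C([H])[C@@H](OCc1ccc(OC)cc1)C/C(C)=C/B1OC(C)(C)C(C)(C)O1 | intermediate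
13 | (3E,5R,6S,7S,9E)-6-ethynyl-7-[(4-methoxybenzyl)oxy]-3,9-dimethyl-10-(4,4,5,5-tetramethyl-1,3,2-dioxaborolan-2-yl)deca-1,3,9-trien-5-ol | C=C/C(C)=C/[C@@H](O)[C@H](C#C)[C@@H](OCc1ccc(OC)cc1)C/C(C)=C/B1OC(C)(C)C(C)(C)O1 | intermediate
14 | tert-butyl{[(3E,5R,6R,7S,9E)-6-ethynyl-7-[(4-methoxybenzyl)oxy]-3,9-dimethyl-10-(4,4,5,5-tetramethyl-1,3,2-dioxaborolan-2-yl)deca-1,3,9-trien-5-yl]oxy}dimethylsilane | C=C/C(C)=C/[C@@H](O[Si](C)(C)C(C)(C)C)[C@H](C#C)[C@@H](OCc1ccc(OC)cc1)C/C(C)=C/B1OC(C)(C)C(C)(C)O1 | intermediate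
15 | trans-fused Δ3-octalin (C3=C4): 1β-Bpin, 5α-H, 6α-OTBS, 7β-ethynyl, 8α-OPMB, 4-CH3, 10β-CH3 | C#C[C@H]1[C@H](O[Si](C)(C)C(C)(C)C)[C@@H]2[C@@](C)(C[C@@H]1OCc1ccc(OC)cc1)[C@H](B1OC(C)(C)C(C)(C)O1)CC=C2C | intermediate
16 | as 15 with free 8α-OH: 1β-Bpin, 5α-H, 6α-OTBS, 7β-ethynyl, 8α-OH, 4-CH3, 10β-CH3, Δ3 | C#C[C@H]1[C@H](O[Si](C)(C)C(C)(C)C)[C@@H]2[C@@](C)(C[C@@H]1O)[C@H](B1OC(C)(C)C(C)(C)O1)CC=C2C | intermediate
17 | as 16 with 8α-OAc: 1β-Bpin, 5α-H, 6α-OTBS, 7β-ethynyl, 8α-acetoxy, 4-CH3, 10β-CH3, Δ3 | C#C[C@H]1[C@H](O[Si](C)(C)C(C)(C)C)[C@@H]2[C@@](C)(C[C@@H]1OC(C)=O)[C@H](B1OC(C)(C)C(C)(C)O1)CC=C2C | intermediate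
18 | 1β-hydroxy-6α-OTBS-7β-ethynyl-8α-acetoxy-4,10β-dimethyl-trans-Δ3-octalin (5α-H) | C#C[C@H]1[C@H](O[Si](C)(C)C(C)(C)C)[C@@H]2[C@@](C)(C[C@@H]1OC(C)=O)[C@H](O)CC=C2C | intermediate
19 | 1β,4α-dihydroxy-6α-OTBS-7β-ethynyl-8α-acetoxy-4β,10β-dimethyl-trans-decalin (5α-H) | C#C[C@H]1[C@H](O[Si](C)(C)C(C)(C)C)[C@@H]2[C@@](C)(C[C@@H]1OC(C)=O)[C@H](O)CC[C@@]2(C)O | intermediate
20 | methyl 8α-acetoxy-6α-(tert-butyldimethylsilyloxy)-1β,4α-dihydroxyeudesm-11(13)-en-12-oate | C=C(C(=O)OC)[C@H]1[C@H](O[Si](C)(C)C(C)(C)C)[C@@H]2[C@@](C)(C[C@@H]1OC(C)=O)[C@H](O)CC[C@@]2(C)O | intermediate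
21 | methyl 8α-acetoxy-1β,4α,6α-trihydroxyeudesm-11(13)-en-12-oate, (1R,4R,5S,6S,7S,8S,10R) | C=C(C(=O)OC)[C@H]1[C@H](O)[C@@H]2[C@@](C)(C[C@@H]1OC(C)=O)[C@H](O)CC[C@@]2(C)O | target

Total step count: 18 (steps 8 and 9 make the dienal 11 for the convergent step 10).
Longest linear sequence: 16 steps (steps 1–7 and 10–18).

Steps most likely to fail

Step 12. The cycloaddition may erode through poor discrimination between trans and cis ring fusion at the dienophile, or through thermal decomposition of the triene before it cyclises at the temperature a pinacol boronate needs. The fallback replaces the passive boronic ester by a Lewis-acidic boron dienophile. It sets out from 14: KHF2 in MeOH/H2O should give the potassium alkenyltrifluoroborate F1, and SiCl4 in CH2Cl2 at −40 °C should convert it in the flask into the alkenyldichloroborane F2. This LUMO-lowered dienophile is expected to cyclise at −20 to 0 °C with boron endo, which corresponds to the trans-fused alkyldichloroborane F3. Pinacol and Et3N then bring the sequence back to the route at 15. Ether cleavage by the B–Cl species is the limit of this variant, so it is run cold and quenched at once.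

Step 10. The allenylzinc may lose the C8 alkoxide by β-elimination to an enyne, or racemise before it adds, which would erode the chirality transfer. The fallback uses a covalent allenylboron reagent that can do neither. It sets out from 7: ClCO2Me and pyridine should give the propargylic methyl carbonate F4, and anti-SN2′ borylation with B2pin2 (CuOtBu, Xantphos, THF) should give the configurationally stable allenylboronate F5. Heating F5 with 11 in toluene should lead, through a closed six-membered SE2′ transition state, to the same anti adduct after hydrolytic work-up, and the sequence comes back to the route at 13.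

Step 17. The hydroesterification may lose Markovnikov regiocontrol at the hindered alkyne, or the acid co-catalyst may remove the silyl group so that the acyl–palladium species closes to a lactone. The fallback fixes the regiochemistry before the carbonylation. It sets out from 19: Markovnikov hydrosilylation with Et3SiH and [(C5Me5)Ru(NCMe)3]PF6 should give the α-vinylsilane F6, and iododesilylation with N-iodosuccinimide and 2,6-lutidine in (CF3)2CHOH should give the 2-iodoalkene F7. Base-buffered methoxycarbonylation (Pd(PPh3)4, CO, MeOH, Et3N, 50 °C) then comes back to the route at 20.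

Further compounds
F1 | step 12 | potassium trifluoroborate analogue of 14 (BF3K in place of Bpin on C1) | C=C/C(C)=C/[C@@H](O[Si](C)(C)C(C)(C)C)[C@H](C#C)[C@@H](OCc1ccc(OC)cc1)C/C(C)=C/[B-](F)(F)F.[K+]
F2 | step 12 | alkenyldichloroborane analogue of 14 (BCl2 in place of Bpin on C1) | C=C/C(C)=C/[C@@H](O[Si](C)(C)C(C)(C)C)[C@H](C#C)[C@@H](OCc1ccc(OC)cc1)C/C(C)=C/B(Cl)Cl
F3 | step 12 | dichloroborane analogue of 15 (1β-BCl2, trans-fused Δ3-octalin) | C#C[C@H]1[C@H](O[Si](C)(C)C(C)(C)C)[C@@H]2[C@@](C)(C[C@@H]1OCc1ccc(OC)cc1)[C@H](B(Cl)Cl)CC=C2C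
F4 | step 10 | (3S,4S,6E)-4-[(4-methoxybenzyl)oxy]-6-methyl-7-(4,4,5,5-tetramethyl-1,3,2-dioxaborolan-2-yl)hept-6-en-1-yn-3-yl methyl carbonate | C#C[C@H](OC(=O)OC)[C@@H](OCc1ccc(OC)cc1)C/C(C)=C/B1OC(C)(C)C(C)(C)O1
F5 | step 10 | (aS,4S,6E)-allenylboronate: 1,7-bis(4,4,5,5-tetramethyl-1,3,2-dioxaborolan-2-yl)-4-[(4-methoxybenzyl)oxy]-6-methylhepta-1,2,6-triene | CC1(C)OB(OC1(C)C)C([H])=[C@@]=C([H])[C@@H](OCc1ccc(OC)cc1)C/C(C)=C/B1OC(C)(C)C(C)(C)O1
F6 | step 17 | α-vinylsilane from 19: C7–C(=CH2)SiEt3, otherwise as 19 | CC[Si](CC)(CC)C(=C)[C@H]1[C@H](O[Si](C)(C)C(C)(C)C)[C@@H]2[C@@](C)(C[C@@H]1OC(C)=O)[C@H](O)CC[C@@]2(C)O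
F7 | step 17 | 2-iodoalkene from F6: C7–C(I)=CH2, otherwise as 19 | C=C(I)[C@H]1[C@H](O[Si](C)(C)C(C)(C)C)[C@@H]2[C@@](C)(C[C@@H]1OC(C)=O)[C@H](O)CC[C@@]2(C)O
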